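**Retrosynthetic overview**
- Target ⇒ its bis(benzyl ether) by hydrogenolysis. The C3–CH2Ar bond comes from C-alkylation of the alkoxide–enolate of an α-hydroxy-β-(arylmethyl)butyrolactone, anti to the C4 substituent (sets C3).
- C3–O bond: electrophilic hydroxylation of the enolate of the (R)-β-(arylmethyl)-γ-butyrolactone.
- Ring C5–O1 bond (key step, the only catalyst-controlled stereocentre, C4): enantioselective Baeyer–Villiger desymmetrisation of a prochiral 3-(arylmethyl)cyclobutanone.
- Cyclobutanone: [2+2] of dichloroketene with O-benzylated 4-allyl-2,6-dimethoxyphenol, then dechlorination.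
- Ring order: both arenes are bought; the cyclobutanone ring is made first and is then expanded to the lactone ring; no other ring is formed.

Assumption: the SMILES is read as the (3S,4S) lactone (the two benzyl groups trans, 3-OH cis to the 4-benzyl group); both phenols are carried as benzyl ethers.

**Step 1**
Reactants: 1 4-allyl-2,6-dimethoxyphenol
Product: 2 5-allyl-2-(benzyloxy)-1,3-dimethoxybenzene
Conditions: BnBr (1.2 equiv), K2CO3 (2 equiv), DMF, 60 °C
Reagents that add atoms: benzyl bromide, BrCc1ccccc1
Why: Williamson etherification of the phenoxide protects the phenol against the acylating, oxidising and strongly basic conditions that follow; no stereocentre is involved.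

**Step 2**
Reactants: 2 5-allyl-2-(benzyloxy)-1,3-dimethoxybenzene; 3 trichloroacetyl chloride
Product: 5 3-[4-(benzyloxy)-3,5-dimethoxybenzyl]cyclobutan-1-one, via dichlorocyclobutanone 4 (not isolated)
Conditions: Zn–Cu couple, Et2O–DME, rt; filter, concentrate; then Zn, AcOH, 60 °C
Reagents that add atoms: none
Why: Thermal [2+2] ketene–alkene cycloaddition of dichloroketene (carbonyl carbon bonds to the terminal alkene carbon) followed by zinc reductive dechlorination gives the 3-substituted cyclobutanone, which is achiral because C1 and C3 lie on a mirror plane.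

**Step 3**
Reactants: 5 3-[4-(benzyloxy)-3,5-dimethoxybenzyl]cyclobutan-1-one
Product: 6 (R)-4-[4-(benzyloxy)-3,5-dimethoxybenzyl]dihydrofuran-2(3H)-one
Conditions: C2-symmetric imidodiphosphoric acid built from two 3,3'-bis(2,4,6-triethylphenyl)-BINOL units (5 mol %, the enantiomer that furnishes the (R) lactone), 35% aq H2O2 (1.5 equiv), CHCl3, −40 °C
Reagents that add atoms: hydrogen peroxide, OO
Why: Proposed new method: a confined imidodiphosphoric acid as chiral catalyst for the H2O2 Baeyer–Villiger desymmetrisation of a 3-(arylmethyl)cyclobutanone; the P(=O)OH/P=O pair activates the ketone and H2O2 together, the Criegee perhydrate forms inside the narrow chiral pocket, the arylmethyl arm is held in one quadrant so that only one of the two enantiotopic ring C–C bonds can lie antiperiplanar to the O–O bond, and that CH2 migrates to oxygen with loss of water, forming the ring C–O bond and the (R) centre at C4; the closest known reaction is the H2O2 Baeyer–Villiger desymmetrisation of 3-arylcyclobutanones with open BINOL phosphoric acids, which is only moderately selective for 3-benzyl substrates, and imidodiphosphoric acids are already known to activate H2O2 in asymmetric sulfoxidation; the catalyst antipode is chosen by a test run so that 6 is formed.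

**Step 4**
Reactants: 6 (R)-4-[4-(benzyloxy)-3,5-dimethoxybenzyl]dihydrofuran-2(3H)-one
Product: 8 (3R,4S)-4-[4-(benzyloxy)-3,5-dimethoxybenzyl]-3-hydroxydihydrofuran-2(3H)-one, via sodium enolate 7 (not isolated)
Conditions: NaN(SiMe3)2 (1.2 equiv), THF, −78 °C; then 2-(phenylsulfonyl)-3-phenyloxaziridine (1.5 equiv), −78 °C; AcOH quench
Reagents that add atoms: 2-(phenylsulfonyl)-3-phenyloxaziridine, O=S(=O)(N1OC1c1ccccc1)c1ccccc1
Why: Davis oxaziridine hydroxylation of the lactone enolate makes the C3–O bond, mainly anti to the C4 benzyl group (3,4-trans); the C3 configuration is erased again in step 6, so the epimer ratio does not matter and C4 is untouched.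

**Step 5**
Reactants: 9 [4-(benzyloxy)-3-methoxyphenyl]methanol
Product: 10 1-(benzyloxy)-4-(bromomethyl)-2-methoxybenzene
Conditions: PBr3 (0.4 equiv), Et2O, 0 °C; used at once
Reagents that add atoms: phosphorus tribromide, BrP(Br)Br
Why: Conversion of a benzylic alcohol to the bromide through its bromophosphite (SN2) gives the electrophile for step 6; no stereocentre is involved.

**Step 6**
Reactants: 8 (3R,4S)-4-[4-(benzyloxy)-3,5-dimethoxybenzyl]-3-hydroxydihydrofuran-2(3H)-one; 10 1-(benzyloxy)-4-(bromomethyl)-2-methoxybenzene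
Product: 12 (3S,4S)-3-[4-(benzyloxy)-3-methoxybenzyl]-4-[4-(benzyloxy)-3,5-dimethoxybenzyl]-3-hydroxydihydrofuran-2(3H)-one, via dilithium dianion 11 (not isolated)
Conditions: LiN(iPr)2 (2.3 equiv), THF–DMPU, −78 to −40 °C; then 10 (1.3 equiv), −78 to −20 °C; AcOH quench
Reagents that add atoms: none
Why: SN2 C-alkylation of the alkoxide–enolate dianion of an α-hydroxy lactone; the benzylic bromide attacks the planar C3 anti to the C4 benzyl group, so the new benzyl group ends trans to it and the hydroxyl cis, which is the (3S) configuration.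

**Step 7**
Reactants: 12 (3S,4S)-3-[4-(benzyloxy)-3-methoxybenzyl]-4-[4-(benzyloxy)-3,5-dimethoxybenzyl]-3-hydroxydihydrofuran-2(3H)-one
Product: 13 (3S,4S)-3-hydroxy-3-(4-hydroxy-3-methoxybenzyl)-4-(4-hydroxy-3,5-dimethoxybenzyl)dihydrofuran-2(3H)-one
Conditions: H2 (1 atm), 10% Pd/C, EtOAc–MeOH, rt
Reagents that add atoms: none
Why: Catalytic hydrogenolysis cleaves both aryl benzyl ethers; the lactone, the tertiary alcohol and the two stereocentres (neither benzylic to oxygen) are unaffected.

**Compound list**
1 | 4-allyl-2,6-dimethoxyphenol | C=CCc1cc(OC)c(O)c(OC)c1 | starting material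
2 | 5-allyl-2-(benzyloxy)-1,3-dimethoxybenzene | C=CCc1cc(OC)c(OCc2ccccc2)c(OC)c1 | intermediate
3 | trichloroacetyl chloride | ClC(=O)C(Cl)(Cl)Cl | starting material
4 | (±)-3-[4-(benzyloxy)-3,5-dimethoxybenzyl]-2,2-dichlorocyclobutan-1-one | O=C1CC(Cc2cc(OC)c(OCc3ccccc3)c(OC)c2)C1(Cl)Cl | intermediate (not isolated)
5 | 3-[4-(benzyloxy)-3,5-dimethoxybenzyl]cyclobutan-1-one (achiral) | O=C1CC(Cc2cc(OC)c(OCc3ccccc3)c(OC)c2)C1 | intermediate
6 | (R)-4-[4-(benzyloxy)-3,5-dimethoxybenzyl]dihydrofuran-2(3H)-one | O=C1C[C@@H](Cc2cc(OC)c(OCc3ccccc3)c(OC)c2)CO1 | intermediate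
7 | sodium (R)-4-[4-(benzyloxy)-3,5-dimethoxybenzyl]-4,5-dihydrofuran-2-olate | [Na+].[O-]C1=C[C@@H](Cc2cc(OC)c(OCc3ccccc3)c(OC)c2)CO1 | intermediate (not isolated)
8 | (3R,4S)-4-[4-(benzyloxy)-3,5-dimethoxybenzyl]-3-hydroxydihydrofuran-2(3H)-one | O[C@H]1C(=O)OC[C@@H]1Cc1cc(OC)c(OCc2ccccc2)c(OC)c1 | intermediate
9 | [4-(benzyloxy)-3-methoxyphenyl]methanol | OCc1ccc(OCc2ccccc2)c(OC)c1 | starting material
10 | 1-(benzyloxy)-4-(bromomethyl)-2-methoxybenzene | BrCc1ccc(OCc2ccccc2)c(OC)c1 | intermediate
11 | dilithium (S)-4-[4-(benzyloxy)-3,5-dimethoxybenzyl]-4,5-dihydrofuran-2,3-bis(olate) | [Li+].[Li+].[O-]C1=C([O-])[C@@H](Cc2cc(OC)c(OCc3ccccc3)c(OC)c2)CO1 | intermediate (not isolated)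
12 | (3S,4S)-3-[4-(benzyloxy)-3-methoxybenzyl]-4-[4-(benzyloxy)-3,5-dimethoxybenzyl]-3-hydroxydihydrofuran-2(3H)-one | COc1cc(C[C@@]2(O)C(=O)OC[C@@H]2Cc2cc(OC)c(OCc3ccccc3)c(OC)c2)ccc1OCc1ccccc1 | intermediate
13 | (3S,4S)-3-hydroxy-3-(4-hydroxy-3-methoxybenzyl)-4-(4-hydroxy-3,5-dimethoxybenzyl)dihydrofuran-2(3H)-one | COc1cc(C[C@@]2(O)C(=O)OC[C@@H]2Cc2cc(OC)c(O)c(OC)c2)ccc1O | target

**Step count**
Total steps: 7. Longest linear sequence: 6 (steps 1, 2, 3, 4, 6, 7); step 5 is a one-step side branch.

**Steps most likely to fail**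

Step 2 ([2+2] and dechlorination). The risks are a modest yield with a monosubstituted alkene and acylation of the electron-rich ring by the acid chloride. The fallback sets out from 2 and uses a keteniminium instead of a ketene: N,N-dimethylacetamide activated with Tf2O and 2,4,6-collidine in ClCH2CH2Cl at reflux adds to the alkene to give N-{3-[4-(benzyloxy)-3,5-dimethoxybenzyl]cyclobutylidene}-N-methylmethanaminium triflate F1. Hydrolysis with aqueous NaHCO3 gives the cyclobutanone directly, with no zinc and no chlorinated intermediate, and the route is rejoined at 5.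

Step 3 (the proposed new Baeyer–Villiger catalyst). The risks are low enantioselectivity or rate with the flexible arylmethyl arm, and an unknown sense of induction. The fallback uses known chemistry and sets out from 5. Enantioselective deprotonation with LiN[CH(Me)Ph]2 (the antipode that leads to the R series) in the presence of Me3SiCl at −100 °C gives (R)-({3-[4-(benzyloxy)-3,5-dimethoxybenzyl]cyclobut-1-en-1-yl}oxy)trimethylsilane F2. Titrated ozonolysis of the enol ether double bond at −78 °C with NaBH4 work-up gives (R)-3-[4-(benzyloxy)-3,5-dimethoxybenzyl]-4-hydroxybutanoic acid F3, which lactonises on acidification, and the route is rejoined at 6. In either variant, 8 or 12 can be recrystallised to raise the ee.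

Step 6 (dianion alkylation). The risks are incomplete formation of the dianion, O-alkylation, and decomposition of the labile bromide. The fallback sets out from 8 and replaces SN2 alkylation by aldol addition and reductive removal of the carbinol. The same dianion is added at −78 °C to commercial 4-(benzyloxy)-3-methoxybenzaldehyde, again anti to the C4 benzyl group, to give (3R,4S)-3-{[4-(benzyloxy)-3-methoxyphenyl](hydroxy)methyl}-4-[4-(benzyloxy)-3,5-dimethoxybenzyl]-3-hydroxydihydrofuran-2(3H)-one F4 as a mixture of carbinol epimers. Hydrogenolysis (H2, 10% Pd/C, AcOH, cat. HClO4) removes the benzylic hydroxyl together with both benzyl ethers and rejoins the route at the target 13; step 5 is then not needed.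

**Further compounds**
F1 | step 2 | N-{3-[4-(benzyloxy)-3,5-dimethoxybenzyl]cyclobutylidene}-N-methylmethanaminium triflate | C[N+](C)=C1CC(Cc2cc(OC)c(OCc3ccccc3)c(OC)c2)C1.[O-]S(=O)(=O)C(F)(F)F
F2 | step 3 | (R)-({3-[4-(benzyloxy)-3,5-dimethoxybenzyl]cyclobut-1-en-1-yl}oxy)trimethylsilane | C[Si](C)(C)OC1=C[C@H](Cc2cc(OC)c(OCc3ccccc3)c(OC)c2)C1
F3 | step 3 | (R)-3-[4-(benzyloxy)-3,5-dimethoxybenzyl]-4-hydroxybutanoic acid | OC(=O)C[C@@H](Cc1cc(OC)c(OCc2ccccc2)c(OC)c1)CO
F4 | step 6 | (3R,4S)-3-{[4-(benzyloxy)-3-methoxyphenyl](hydroxy)methyl}-4-[4-(benzyloxy)-3,5-dimethoxybenzyl]-3-hydroxydihydrofuran-2(3H)-one (carbinol epimers) | COc1cc(C(O)[C@@]2(O)C(=O)OC[C@@H]2Cc2cc(OC)c(OCc3ccccc3)c(OC)c2)ccc1OCc1ccccc1
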